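(Readings and results were generated by integration with constants of no real substance, and the scatter is random.)

Count the starting material, a conserved quantity: each molecule ends as starting material, target, over-reacted product or quenched substrate.

| flask | starting material | reagent in the second phase | protic impurity | remark | time | volume of the second phase over the first |
|---|---|---|---|---|---|---|
| larch | 1.9 M | 1.5 equiv | 0.053 M | run made earlier |  |  |
| elm | 1.9 M | 1.5 equiv | 0.084 M | run made earlier |  |  |
| flask | 1.9 M | 1.50 equiv | 0.0380 M |  | 10 min | 1.0 |

| run | time / min | target / % |
|---|---|---|
| larch | 1.33 | 7.4 |
| larch | 3.00 | 22.0 |
| larch | 4.00 | 30.9 |
| larch | 6.00 | 43.0 |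
| larch | 8.00 | 53.3 |
| larch | 10.0 | 58.7 |
| elm | 1.33 | 6.5 |
| elm | 3.00 | 22.0 |
| elm | 4.00 | 29.8 |
| elm | 6.00 | 42.9 |
| elm | 8.00 | 52.1 |
| elm | 10.0 | 57.0 |

(standard deviation of a reading: 0.5 percentage points)

- in the second phase: reagent in the second phase; everything else is in the first
- charges count per volume of the first phase; a concentration in a rate is the amount of a species over the volume of its own phase; every rate counts per litre of the first phase
- steps under discussion: starting material + reagent in the reaction phase -> target; reagent in the reaction phase + target -> over-reacted product; reagent in the reaction phase <-> reagent in the second phase; starting material + protic impurity -> quenched substrate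
- the earlier runs hold the two phases in the same ratio of volumes as the flask asked about

- target at 10 min, in percent of the starting material charged
- the change that raises the amount of target at 10 min, in percent of the starting material charged most ("none" if none brings more than 2 percentage points) (noon / midnight / none)
- amount of target at 10 min, in percent of the starting material charged, after noon

Solve both ends and join them. At the late end, let each protic impurity take one starting material, which leaves the flask a ceiling of 98.0 %, that is one minus c(protic impurity)/c(starting material). At the early end, the target climbs in both runs. Join the two with a pseudo-first-order curve, target = ceiling × (1 − e^−θ).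

Read θ from each run's last reading, with that run's own ceiling: larch gives 0.926, elm 0.907. Take the mean, 0.917, the exponent θ: how many e-foldings towards its ceiling the target has made in the time.

Now test it. Larch at 4.00 min gives 0.383, a fraction 0.414 of its final θ for a fraction 0.400 of the time, so in larch θ grows about in step with time up to that reading. My flask figure is 58.8 %.

One number does not part the changes, though. I take both to double the first flux of reagent, but I expect the doubled amount to last longer, so I choose midnight and give no figure for noon.

The forecast says 59.4 % (58.6 % to 60.2 %), and 64.5 % after noon, with “Noon is best, though not by a certain margin”.

The flask gives 58.9 %. The best change is midnight, worth 13 percentage points against 3.8 points for noon, and noon reaches 62.8 %.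

    starting material + reagent in the reaction phase → target (k = 0.00280 L mol⁻¹ s⁻¹)
    reagent in the reaction phase + target → over-reacted product (k = 3.80 × 10⁻⁴ L mol⁻¹ s⁻¹)
    reagent in the reaction phase ⇌ reagent in the second phase, rate k3*([reagent in the reaction phase] - [reagent in the second phase]/K3) per volume of the first phase (partition coefficient = 1.20, kL = 0.00510 s⁻¹)
    starting material + protic impurity → quenched substrate (k = 1.20 L mol⁻¹ s⁻¹)

Carry θ to the same flask read at 25 min: scaled with time it is 2.29, and the curve gives 88.1 %. That neighbour holds 71.6 % target, 17 points lower, with 10.4 % starting material left and 16.0 % over-reacted product.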